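**Retrosynthetic overview**

1. The target is a 5-(arylmethyl)-6-hydroxy-8-methoxy-3-methylisocoumarin. Its bicyclic core (C1, O2, C3 to C8a) is a pentaketide in which C5, the carbon carrying the ring A benzyl group, is the central carbon of an open-chain 1,3-diketone (carbonyls at the future C4a and C6); the strategy rests on this.
2. Cutting C4a–C8a (aldol) and C1–O2 (lactone) opens ring B and the pyranone (ring C) to a C-benzylated diketo-dioxinone whose terminal methyl ketone is masked as a dioxolane.
3. That chain is cut at C5–C4a (acylation of a keto-dioxinone dianion by the N-methoxy-N-methylamide of ketal-protected acetoacetic acid) and at C6–C7 (acylation of lithiated 2,2,6-trimethyl-1,3-dioxin-4-one by the ring A dihydrocinnamoyl imidazolide).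
4. The ring A acid comes from 3,5-bis(benzyloxy)benzyl alcohol by formylation of the symmetrical arene, chelation-controlled differentiation of its two oxygens, two-carbon homologation and hydrogenation.
5. Ring order: ring A is bought; ring B and then ring C form in one flask; silylation of O6, methylation of O8 and desilylation finish the route.

Key step: step 11

Remark: the benzyl-bearing diketone carbon of the key-step precursor is enolisable, so that compound is a racemic tautomer mixture drawn without configuration, and the target is achiral; below, ArCH2 stands for the [2-methoxy-6-(methoxymethyl)-4-(triisopropylsilyloxy)phenyl]methyl group and TIPS for triisopropylsilyl.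

**Route**

Step 1
Reactants: 1 3,5-bis(benzyloxy)benzyl alcohol
Product: 2 1,3-bis(benzyloxy)-5-(methoxymethyl)benzene
Conditions: NaH, MeI, THF, 0 °C → rt
Reagents that add atoms: iodomethane, CI
Why: Williamson etherification of the primary benzylic alkoxide should be clean because no other acidic or electrophilic site is present.

Step 2
Reactants: 2 1,3-bis(benzyloxy)-5-(methoxymethyl)benzene
Product: 3 2,4-bis(benzyloxy)-6-(methoxymethyl)benzaldehyde
Conditions: POCl3, DMF, 0 → 70 °C; then H2O
Reagents that add atoms: N,N-dimethylformamide, CN(C)C=O; water, O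
Why: Vilsmeier–Haack formylation of the mirror-symmetric resorcinol diether should occur at one of the two equivalent positions next to the CH2OMe group (ortho to one benzyloxy, para to the other) and not at the position flanked by both ethers, as is usual for 3,5-dialkoxytoluenes, so the carbon substituent is placed before the two oxygens are told apart.

Step 3
Reactants: 3 2,4-bis(benzyloxy)-6-(methoxymethyl)benzaldehyde
Product: 4 4-(benzyloxy)-2-hydroxy-6-(methoxymethyl)benzaldehyde
Conditions: MgBr2·OEt2, toluene–Et2O, 80 °C; then 1 M HCl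
Reagents that add atoms: none
Why: Chelation of magnesium between the formyl oxygen and the ortho ether oxygen activates only that benzyl ether for bromide attack (chelation-controlled dealkylation of ortho-alkoxy aryl carbonyl compounds), while the para benzyl ether and the aliphatic methyl ether, which cannot form the six-membered chelate, should remain.

Step 4
Reactants: 4 4-(benzyloxy)-2-hydroxy-6-(methoxymethyl)benzaldehyde
Product: 5 4-(benzyloxy)-2-methoxy-6-(methoxymethyl)benzaldehyde
Conditions: MeI, K2CO3, DMF, rt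
Reagents that add atoms: iodomethane, CI
Why: O-Methylation of a salicylaldehyde-type phenol with MeI and carbonate is routine and fixes the ring A pattern (OMe ortho, protected OH para to the future benzylic carbon).

Step 5
Reactants: 5 4-(benzyloxy)-2-methoxy-6-(methoxymethyl)benzaldehyde
Product: 6 benzyl (E)-3-[4-(benzyloxy)-2-methoxy-6-(methoxymethyl)phenyl]prop-2-enoate
Conditions: (EtO)2P(O)CH2CO2Bn, NaH, THF, 0 °C → rt
Reagents that add atoms: benzyl 2-(diethoxyphosphoryl)acetate, CCOP(=O)(OCC)CC(=O)OCc1ccccc1
Why: Horner–Wadsworth–Emmons olefination of a non-enolisable aryl aldehyde with a stabilised phosphonate anion should give the E-cinnamate, whose geometry is irrelevant because the alkene is reduced next.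

Step 6
Reactants: 6 benzyl (E)-3-[4-(benzyloxy)-2-methoxy-6-(methoxymethyl)phenyl]prop-2-enoate
Product: 7 3-[4-hydroxy-2-methoxy-6-(methoxymethyl)phenyl]propanoic acid
Conditions: H2 (1 atm), 10% Pd/C, EtOAc–EtOH, rt
Reagents that add atoms: none
Why: Catalytic hydrogenation should saturate the alkene and hydrogenolyse both the benzyl ester and the aryl benzyl ether in one operation, the unactivated ArCH2–OMe ether being cleaved far more slowly.

Step 7
Reactants: 7 3-[4-hydroxy-2-methoxy-6-(methoxymethyl)phenyl]propanoic acid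
Product: 9 3-[2-methoxy-6-(methoxymethyl)-4-(triisopropylsilyloxy)phenyl]propanoic acid, via silyl ester silyl ether 8 (not isolated)
Conditions: TIPSCl (2.5 equiv), imidazole, DMF, rt; then K2CO3, MeOH–THF–H2O, 0 °C; citric acid work-up
Reagents that add atoms: chlorotriisopropylsilane, CC(C)[Si](Cl)(C(C)C)C(C)C
Why: Exhaustive silylation followed by brief mild basic hydrolysis should cleave only the far more labile silyl ester and leave the hindered aryl silyl ether (selective silyl ester cleavage).

Step 8
Reactants: 9 3-[2-methoxy-6-(methoxymethyl)-4-(triisopropylsilyloxy)phenyl]propanoic acid; 10 2,2,6-trimethyl-4H-1,3-dioxin-4-one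
Product: 12 6-[4-(2-methoxy-6-(methoxymethyl)-4-(triisopropylsilyloxy)phenyl)-2-oxobutyl]-2,2-dimethyl-4H-1,3-dioxin-4-one, via acyl imidazole 11 (not isolated)
Conditions: 9, CDI, THF, rt; added to 10 (2.5 equiv), LiN(SiMe3)2, THF, −78 → −30 °C; AcOH quench
Reagents that add atoms: 1,1'-carbonyldiimidazole, O=C(n1ccnc1)n1ccnc1 (imidazolyl group of intermediate 11 only; none of its atoms remain in 12)
Why: Claisen-type C-acylation of the lithium dienolate of the dioxinone at its exocyclic methyl carbon by an acyl imidazole is the standard entry to keto-dioxinones, the excess dienolate compensating for deprotonation of the more acidic product.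

Step 9
Reactants: 13 ethyl 2-(2-methyl-1,3-dioxolan-2-yl)acetate
Product: 14 N-methoxy-N-methyl-2-(2-methyl-1,3-dioxolan-2-yl)acetamide
Conditions: MeNH(OMe)·HCl, iPrMgCl, THF, −20 → 0 °C
Reagents that add atoms: N,O-dimethylhydroxylamine hydrochloride, CNOC.Cl
Why: Aminolysis of the ester by the chloromagnesium amide of N,O-dimethylhydroxylamine is a standard one-step amide synthesis to which the base-stable dioxolane is inert.

Step 10
Reactants: 12 6-[4-(2-methoxy-6-(methoxymethyl)-4-(triisopropylsilyloxy)phenyl)-2-oxobutyl]-2,2-dimethyl-4H-1,3-dioxin-4-one; 14 N-methoxy-N-methyl-2-(2-methyl-1,3-dioxolan-2-yl)acetamide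
Product: 15 6-[3-(ArCH2)-5-(2-methyl-1,3-dioxolan-2-yl)-2,4-dioxopentyl]-2,2-dimethyl-4H-1,3-dioxin-4-one
Conditions: LiN(iPr)2 (2.3 equiv), THF, −78 °C; then 14, −78 → −40 °C; AcOH quench at −78 °C
Reagents that add atoms: none
Why: Double deprotonation gives the dianion (first at the CH2 between dioxinone and ketone, then at the CH2 carrying the ArCH2 group), whose second, more basic carbanion is acylated by the N-methoxy-N-methylamide through a stable chelated tetrahedral adduct (dianion Claisen condensation), so the benzyl group ends up on the central carbon of the new 1,3-diketone.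

Step 11
Reactants: 15 6-[3-(ArCH2)-5-(2-methyl-1,3-dioxolan-2-yl)-2,4-dioxopentyl]-2,2-dimethyl-4H-1,3-dioxin-4-one
Product: 18 6,8-dihydroxy-5-(ArCH2)-3-methyl-1H-isochromen-1-one, via benzodioxinone ketal 16 (not isolated), via benzodioxinone methyl ketone 17 (not isolated)
Conditions: Et3N, CH2Cl2, rt; then TFA, H2O, 0 °C → rt
Reagents that add atoms: water, O
Why: Et3N enolises the CH2 between dioxinone and ketone to a dienolate whose dioxinone ring carbon (future C8a) adds to the ketone next to the ketal arm (future C4a), and loss of water plus enolisation of the benzyl-bearing CH aromatise ring B as benzodioxinone 16. Aqueous TFA then hydrolyses the dioxolane to methyl ketone 17, whose enol oxygen adds to the acetonide carbonyl and expels the acetone hemiketal, closing the pyranone (C1–O2) and freeing O8–H. The closest known chemistry is the amine-induced aldol aromatisation of diketo-dioxinones to resorcylate acetonides, followed by acid-mediated enol lactonisation of 2-(2-oxopropyl)benzoate derivatives to 3-methylisocoumarins. Ring B closes by a 6-(enolendo)-exo-trig aldol and ring C by a 6-exo-trig addition–elimination at the acyl carbon; no stereocentre is formed, and the labile centre of 15 becomes aromatic C5. The step needs carbon–carbon closure onto one ketone only and oxygen (not carbon) acylation in the lactonisation: attack on the other ketone would give a four-membered ring, Claisen-type closure through the diketone carbon is disfavoured because the benzyl group would make it quaternary and non-aromatisable, and the ketal withholds the methyl ketone from the basic stage (where carbon acylation to a naphthalenediol would compete) until acid is present. The benzyl group is a spectator on C5 throughout.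

Step 12
Reactants: 18 6,8-dihydroxy-5-(ArCH2)-3-methyl-1H-isochromen-1-one
Product: 19 8-hydroxy-5-(ArCH2)-3-methyl-6-(triisopropylsilyloxy)-1H-isochromen-1-one
Conditions: TIPSCl (1.5 equiv), imidazole, DMF, rt
Reagents that add atoms: chlorotriisopropylsilane, CC(C)[Si](Cl)(C(C)C)C(C)C
Why: Silylation with a bulky silyl chloride should take only the free O6–H, because O8–H is locked in a hydrogen bond to the peri lactone carbonyl (chelation-based site selectivity), and any ring A phenol set free in step 11 would be re-silylated to the same product.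

Step 13
Reactants: 19 8-hydroxy-5-(ArCH2)-3-methyl-6-(triisopropylsilyloxy)-1H-isochromen-1-one
Product: 20 8-methoxy-5-(ArCH2)-3-methyl-6-(triisopropylsilyloxy)-1H-isochromen-1-one
Conditions: MeI, K2CO3 (anhydrous), acetone, 50 °C
Reagents that add atoms: iodomethane, CI
Why: With every other hydroxyl blocked, Williamson methylation of the chelated phenol under anhydrous carbonate conditions should deliver the 8-methyl ether, hindered aryl silyl ethers being tolerated in dry acetone.

Step 14
Reactants: 20 8-methoxy-5-(ArCH2)-3-methyl-6-(triisopropylsilyloxy)-1H-isochromen-1-one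
Product: 21 6-hydroxy-5-{[4-hydroxy-2-methoxy-6-(methoxymethyl)phenyl]methyl}-8-methoxy-3-methyl-1H-isochromen-1-one (CNP0481202.0)
Conditions: n-Bu4NF, AcOH, THF, 0 °C
Reagents that add atoms: none
Why: Fluoride cleaves both aryl silyl ethers (fluoride-mediated desilylation), and the acetic acid buffer keeps the phenoxides protonated so that the lactone and the methyl ethers are untouched.

**Compound list**

1 | 3,5-bis(benzyloxy)benzyl alcohol | OCc1cc(OCc2ccccc2)cc(OCc2ccccc2)c1 | starting material
2 | 1,3-bis(benzyloxy)-5-(methoxymethyl)benzene | COCc1cc(OCc2ccccc2)cc(OCc2ccccc2)c1 | intermediate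
3 | 2,4-bis(benzyloxy)-6-(methoxymethyl)benzaldehyde | COCc1cc(OCc2ccccc2)cc(OCc2ccccc2)c1C=O | intermediate
4 | 4-(benzyloxy)-2-hydroxy-6-(methoxymethyl)benzaldehyde | COCc1cc(OCc2ccccc2)cc(O)c1C=O | intermediate
5 | 4-(benzyloxy)-2-methoxy-6-(methoxymethyl)benzaldehyde | COCc1cc(OCc2ccccc2)cc(OC)c1C=O | intermediate
6 | benzyl (E)-3-[4-(benzyloxy)-2-methoxy-6-(methoxymethyl)phenyl]prop-2-enoate | COCc1cc(OCc2ccccc2)cc(OC)c1/C=C/C(=O)OCc1ccccc1 | intermediate
7 | 3-[4-hydroxy-2-methoxy-6-(methoxymethyl)phenyl]propanoic acid | COCc1cc(O)cc(OC)c1CCC(=O)O | intermediate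
8 | triisopropylsilyl 3-[2-methoxy-6-(methoxymethyl)-4-(triisopropylsilyloxy)phenyl]propanoate | COCc1cc(O[Si](C(C)C)(C(C)C)C(C)C)cc(OC)c1CCC(=O)O[Si](C(C)C)(C(C)C)C(C)C | intermediate
9 | 3-[2-methoxy-6-(methoxymethyl)-4-(triisopropylsilyloxy)phenyl]propanoic acid | COCc1cc(O[Si](C(C)C)(C(C)C)C(C)C)cc(OC)c1CCC(=O)O | intermediate
10 | 2,2,6-trimethyl-4H-1,3-dioxin-4-one | CC1=CC(=O)OC(C)(C)O1 | starting material
11 | 1-(1H-imidazol-1-yl)-3-[2-methoxy-6-(methoxymethyl)-4-(triisopropylsilyloxy)phenyl]propan-1-one | COCc1cc(O[Si](C(C)C)(C(C)C)C(C)C)cc(OC)c1CCC(=O)n1ccnc1 | intermediate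
12 | 6-[4-(2-methoxy-6-(methoxymethyl)-4-(triisopropylsilyloxy)phenyl)-2-oxobutyl]-2,2-dimethyl-4H-1,3-dioxin-4-one | CC1(C)OC(CC(=O)CCc2c(COC)cc(O[Si](C(C)C)(C(C)C)C(C)C)cc2OC)=CC(=O)O1 | intermediate
13 | ethyl 2-(2-methyl-1,3-dioxolan-2-yl)acetate | CCOC(=O)CC1(C)OCCO1 | starting material
14 | N-methoxy-N-methyl-2-(2-methyl-1,3-dioxolan-2-yl)acetamide | CON(C)C(=O)CC1(C)OCCO1 | intermediate
15 | 6-[3-{[2-methoxy-6-(methoxymethyl)-4-(triisopropylsilyloxy)phenyl]methyl}-5-(2-methyl-1,3-dioxolan-2-yl)-2,4-dioxopentyl]-2,2-dimethyl-4H-1,3-dioxin-4-one (racemic, enolisable centre) | CC1(C)OC(CC(=O)C(Cc2c(COC)cc(O[Si](C(C)C)(C(C)C)C(C)C)cc2OC)C(=O)CC2(C)OCCO2)=CC(=O)O1 | intermediate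
16 | 7-hydroxy-6-{[2-methoxy-6-(methoxymethyl)-4-(triisopropylsilyloxy)phenyl]methyl}-2,2-dimethyl-5-[(2-methyl-1,3-dioxolan-2-yl)methyl]-4H-1,3-benzodioxin-4-one | CC1(C)Oc2cc(O)c(Cc3c(COC)cc(O[Si](C(C)C)(C(C)C)C(C)C)cc3OC)c(CC3(C)OCCO3)c2C(=O)O1 | intermediate
17 | 7-hydroxy-6-{[2-methoxy-6-(methoxymethyl)-4-(triisopropylsilyloxy)phenyl]methyl}-2,2-dimethyl-5-(2-oxopropyl)-4H-1,3-benzodioxin-4-one | CC(=O)Cc1c(Cc2c(COC)cc(O[Si](C(C)C)(C(C)C)C(C)C)cc2OC)c(O)cc2OC(C)(C)OC(=O)c12 | intermediate
18 | 6,8-dihydroxy-5-{[2-methoxy-6-(methoxymethyl)-4-(triisopropylsilyloxy)phenyl]methyl}-3-methyl-1H-isochromen-1-one | COCc1cc(O[Si](C(C)C)(C(C)C)C(C)C)cc(OC)c1Cc1c(O)cc(O)c2c(=O)oc(C)cc12 | intermediate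
19 | 8-hydroxy-5-{[2-methoxy-6-(methoxymethyl)-4-(triisopropylsilyloxy)phenyl]methyl}-3-methyl-6-(triisopropylsilyloxy)-1H-isochromen-1-one | COCc1cc(O[Si](C(C)C)(C(C)C)C(C)C)cc(OC)c1Cc1c(O[Si](C(C)C)(C(C)C)C(C)C)cc(O)c2c(=O)oc(C)cc12 | intermediate
20 | 8-methoxy-5-{[2-methoxy-6-(methoxymethyl)-4-(triisopropylsilyloxy)phenyl]methyl}-3-methyl-6-(triisopropylsilyloxy)-1H-isochromen-1-one | COCc1cc(O[Si](C(C)C)(C(C)C)C(C)C)cc(OC)c1Cc1c(O[Si](C(C)C)(C(C)C)C(C)C)cc(OC)c2c(=O)oc(C)cc12 | intermediate
21 | 6-hydroxy-5-{[4-hydroxy-2-methoxy-6-(methoxymethyl)phenyl]methyl}-8-methoxy-3-methyl-1H-isochromen-1-one | COCc1cc(O)cc(OC)c1Cc1c(O)cc(OC)c2c(=O)oc(C)cc12 | target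

**Step count**

Total steps: 14. Longest linear sequence: 13 (steps 1 to 8 and 10 to 14; step 9 is a one-step side branch).

**Steps most likely to fail**

Step 10. Proton transfer from the enolisable amide to the dianion, or slow bond formation at the substituted carbanion, may return 12 unchanged, and 15 may cyclise prematurely on work-up. Fallback, from 14 and 12 back to 15: reduction of 14 with LiAlH4 (THF, −78 → 0 °C) should give 2-(2-methyl-1,3-dioxolan-2-yl)acetaldehyde F1. The dianion of 12 (LiN(iPr)2, THF, −78 °C) should add to this far more electrophilic aldehyde in an aldol reaction to give 6-[3-(ArCH2)-4-hydroxy-5-(2-methyl-1,3-dioxolan-2-yl)-2-oxopentyl]-2,2-dimethyl-4H-1,3-dioxin-4-one F2 as a diastereomer mixture. Oxidation with Dess–Martin periodinane (CH2Cl2, NaHCO3, 0 °C) then returns to 15.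

Step 11. After ketal hydrolysis, acyl substitution at the acetonide carbonyl may stall, and prolonged acid exposure may cause desilylation or protodebenzylation at the electron-rich C5. Fallback, from 16 back to 19: the flask is worked up after the Et3N stage and 16 is isolated. Saponification of the acetonide (aq KOH, THF, 60 °C; expected to remove the ring A silyl group as well) and cold acidification should give 2,4-dihydroxy-5-{[4-hydroxy-2-methoxy-6-(methoxymethyl)phenyl]methyl}-6-[(2-methyl-1,3-dioxolan-2-yl)methyl]benzoic acid F3. Dilute HCl in THF at rt should unmask the ketone, and the resulting 2-(2-oxopropyl)benzoic acid should cyclodehydrate in the classical way to 6,8-dihydroxy-5-{[4-hydroxy-2-methoxy-6-(methoxymethyl)phenyl]methyl}-3-methyl-1H-isochromen-1-one F4. TIPSCl (2.5 equiv) and imidazole then silylate both unchelated phenols and rejoin the route at 19.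

Step 13. Carbonate may remove the silyl group on O6 (para to the lactone carbonyl), which would lead to methylation of both oxygens, or alkylation of the hydrogen-bonded O8–H may be sluggish. Fallback, from 18 back to 21, using a base-stable acetal on O6 instead of a silyl ether: MOMCl and iPr2NEt (CH2Cl2, 0 °C) should give the 6-(methoxymethoxy)-8-hydroxy isocoumarin F5. MeI and K2CO3 (acetone, 50 °C) should give its 8-methyl ether F6. n-Bu4NF with AcOH should remove the ring A silyl ether to give the 6-(methoxymethoxy)-8-methoxy phenol F7, and HCl in MeOH (rt) should cleave the acetal to give 21.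

**Further compounds**

F1 | step 10 | 2-(2-methyl-1,3-dioxolan-2-yl)acetaldehyde | CC1(CC=O)OCCO1
F2 | step 10 | 6-[4-hydroxy-3-{[2-methoxy-6-(methoxymethyl)-4-(triisopropylsilyloxy)phenyl]methyl}-5-(2-methyl-1,3-dioxolan-2-yl)-2-oxopentyl]-2,2-dimethyl-4H-1,3-dioxin-4-one (diastereomer mixture) | CC1(C)OC(CC(=O)C(Cc2c(COC)cc(O[Si](C(C)C)(C(C)C)C(C)C)cc2OC)C(O)CC2(C)OCCO2)=CC(=O)O1
F3 | step 11 | 2,4-dihydroxy-5-{[4-hydroxy-2-methoxy-6-(methoxymethyl)phenyl]methyl}-6-[(2-methyl-1,3-dioxolan-2-yl)methyl]benzoic acid | COCc1cc(O)cc(OC)c1Cc1c(O)cc(O)c(C(=O)O)c1CC1(C)OCCO1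
F4 | step 11 | 6,8-dihydroxy-5-{[4-hydroxy-2-methoxy-6-(methoxymethyl)phenyl]methyl}-3-methyl-1H-isochromen-1-one | COCc1cc(O)cc(OC)c1Cc1c(O)cc(O)c2c(=O)oc(C)cc12
F5 | step 13 | 8-hydroxy-6-(methoxymethoxy)-5-{[2-methoxy-6-(methoxymethyl)-4-(triisopropylsilyloxy)phenyl]methyl}-3-methyl-1H-isochromen-1-one | COCc1cc(O[Si](C(C)C)(C(C)C)C(C)C)cc(OC)c1Cc1c(OCOC)cc(O)c2c(=O)oc(C)cc12
F6 | step 13 | 8-methoxy-6-(methoxymethoxy)-5-{[2-methoxy-6-(methoxymethyl)-4-(triisopropylsilyloxy)phenyl]methyl}-3-methyl-1H-isochromen-1-one | COCc1cc(O[Si](C(C)C)(C(C)C)C(C)C)cc(OC)c1Cc1c(OCOC)cc(OC)c2c(=O)oc(C)cc12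
F7 | step 13 | 5-{[4-hydroxy-2-methoxy-6-(methoxymethyl)phenyl]methyl}-8-methoxy-6-(methoxymethoxy)-3-methyl-1H-isochromen-1-one | COCc1cc(O)cc(OC)c1Cc1c(OCOC)cc(OC)c2c(=O)oc(C)cc12
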